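Amounts in this flask are percents of the substrate charged, and the target column already counts the idle adduct, so the asked sum is that column, read once.

in all of them: gas phase 200 mM (held)
- dusk: substrate 1.4 M; run made earlier
- winter: substrate 2.2 M; run made earlier
- flask: substrate 1.0 M; time 50 min

| run | time / min | target / % | idle adduct / % |
|---|---|---|---|
| dusk | 4.00 | 3 | 1 |
| dusk | 8.00 | 6 | 7 |
| dusk | 15.0 | 15 | 11 |
| dusk | 25.0 | 19 | 13 |
| dusk | 50.0 | 21 | 15 |
| winter | 4.00 | 3 | 3 |
| winter | 12.0 | 9 | 6 |
| winter | 25.0 | 15 | 12 |
| winter | 40.0 | 19 | 15 |
| winter | 50.0 | 20 | 14 |

(scatter of a reading: 1.5 percentage points)

* amount of target and idle adduct together at 50 min, in percent of the substrate charged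
* the change that raises the amount of target and idle adduct together at 50 min, in percent of the substrate charged most ("none" if none brings more than 2 percentage points) (alder / maple / none)
* amount of target and idle adduct together at 50 min, in percent of the substrate charged, after maple

- alder: doubling the transfer coefficient of the gas phase, all else as stated
- maple: doubling the saturation concentration of gas phase, all else as stated

In the proposed steps, side product and over-reaction product have no way out, while target can pass on to over-reaction product. If those steps hold, target with its idle adduct, a resting state of target, is an intermediate: its amount climbs, flattens and falls. Near the top, one number tells how far a reading moves with time. The dusk run, whose charge lies nearer the flask's, gives it: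

late slope = (21% − 19%) / (50.0 min − 25.0 min) = 8.00 × 10⁻⁴ min⁻¹

This late slope, the fraction of the charge gained per minute on the flat stretch of the curve, is a rough reading, since it stands on two readings with a scatter of 1.5 percentage points each.

Going from 1.4 M to 2.2 M moved the reading at 50 min by 1 point, which is less than that scatter. So the flask at 1.0 M is reckoned here at the dusk reading, 21.0%. Both runs stood at one saturation concentration, 200 mM, so they hold no reading of alder or maple, and this reckoning gives no number for either.

The forecast says 37%, higher than the reckoning here, with maple as best change and 50% after it, on the ground that “The percent yield is therefore independent of substrate concentration”.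

The flask gives 21.5%. Its best change is maple, which gains 8.4 points and reaches 29.9%, more than alder's 1.3 points.

    gas phase ⇌ dissolved gas, rate k1*(csat - [dissolved gas]) (kL = 0.450 min⁻¹)
    substrate + dissolved gas → target (k = 0.0960 M⁻¹ min⁻¹)
    substrate → side product (k = 0.0170 min⁻¹)
    dissolved gas + target ⇌ idle adduct, settled at all times (K = 26.0 M⁻¹)
    dissolved gas + target → over-reaction product (k = 0.620 M⁻¹ min⁻¹)

The neighbouring flask is the same charge read earlier, at 30 min. Carried back 20.0 min from 21.5%, the late slope puts that neighbour at:

21.5% − 8.00 × 10⁻⁴ min⁻¹ × 20.0 min = 19.9%

The neighbour flask holds 20.3%, of which 16.6% is idle adduct.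

All runs were generated by integration on assumed constants, and the scatter is random.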